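**Plan**
- Retrosynthetic cuts: C7–Br and C1′–Br (back to a diol), O1–C2 (oxepene), C2–C3, C3=C4 and C4–C5 (side chain), C5a–C9a (cyclohexane), C6–C7 (open chain).
- Enabling feature: C9a is a tertiary carbinol carbon (methyl and O1) next to C5a, which carries C5 trans to O1 on the carbocycle C5a–C6–C7–C8–C9–C9a. This is the retron of an anti aldol between an aldehyde enamine at C5a and a methyl ketone at C9a.
- Forward order: C6–C7 is joined by reverse prenylboration and the chain is trimmed to a keto aldehyde. The six-membered ring closes by the proline aldol, the side chain grows C4, C3 and C2, the seven-membered ring closes at O1–C2, and both bromides come last.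
- Stereochemistry: C7 from the reagent-controlled prenylboration (carried as the epimeric silyl ether, inverted by bromide at the end); C5a and C9a from (S)-proline; C2 from hydride delivery anti to the C9a methyl group; C3=C4 from a Z-selective iodo-olefination.

Key step: step 8

Remark: atoms are labelled as in the target 1-benzoxepine (O1, C2–C5, C5a, C6–C9, C9a; C1′ is the bromomethyl carbon), the given SMILES is read as (2R,5aS,7S,9aS), and (−)-Ipc2BH, the borane made from (+)-α-pinene, is taken as a purchased reagent.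

**Step 1**
Reactants: 1 hex-5-en-2-one
Product: 2 2-(but-3-en-1-yl)-2-methyl-1,3-dioxolane
Conditions: HOCH2CH2OH, p-TsOH·H2O (cat.), toluene, reflux, Dean–Stark
Reagents that add atoms: ethane-1,2-diol OCCO
Why: Acid-catalysed ketalisation with azeotropic removal of water masks the future C9a ketone against the boranes and bases used up to step 5.

**Step 2**
Reactants: 2 alkenyl dioxolane
Product: 4 3-(2-methyl-1,3-dioxolan-2-yl)propanal, via ozonide 3 (not isolated)
Conditions: O3, CH2Cl2, −78 °C; then PPh3, −78 °C → rt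
Reagents that add atoms: ozone [O-][O+]=O
Why: Ozonolysis with reductive work-up cleaves the terminal alkene to the aldehyde (future C7) and leaves the ketal alone.

**Step 3**
Reactants: 4 ketal aldehyde; 5 3-methylbuta-1,2-diene
Product: 8 (3R)-4,4-dimethyl-1-(2-methyl-1,3-dioxolan-2-yl)hex-5-en-3-ol, via prenylborane 6 (not isolated), via borinate 7 (not isolated)
Conditions: (−)-Ipc2BH, 5, THF, −25 °C; then 4, −78 °C; then NaOH, H2O2, 0 °C → rt
Reagents that add atoms: none
Why: Hydroboration of the allene gives the B-prenyl borane, which adds to the aldehyde with allyl transposition through a chair Zimmerman–Traxler transition state (reverse prenylboration), forming C6–C7 with the gem-dimethyl group in place; the isopinocampheyl groups from (+)-α-pinene direct attack to the Si face, which sets C7 as R.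

**Step 4**
Reactants: 8 homoallylic alcohol
Product: 9 tert-butyl{[(3R)-4,4-dimethyl-1-(2-methyl-1,3-dioxolan-2-yl)hex-5-en-3-yl]oxy}dimethylsilane
Conditions: TBSOTf, 2,6-lutidine, CH2Cl2, −78 → 0 °C
Reagents that add atoms: tert-butyldimethylsilyl trifluoromethanesulfonate CC(C)(C)[Si](C)(C)OS(=O)(=O)C(F)(F)F
Why: Silylation with the silyl triflate and a hindered base is the standard way to protect a neopentylic secondary alcohol, and the short time at low temperature should spare the ketal.

**Step 5**
Reactants: 9 silyl ether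
Product: 11 (4R)-4-[(tert-butyldimethylsilyl)oxy]-3,3-dimethyl-6-(2-methyl-1,3-dioxolan-2-yl)hexan-1-ol, via alkylborane 10 (not isolated)
Conditions: 9-BBN, THF, rt → 60 °C; then NaOH, H2O2, 0 °C → rt
Reagents that add atoms: hydrogen peroxide OO
Why: Hydroboration–oxidation places boron and then hydroxyl on the terminal carbon of the vinyl group (anti-Markovnikov, reinforced by the adjacent quaternary carbon), giving the C5 alcohol.

**Step 6**
Reactants: 11 primary alcohol
Product: 12 (5R)-5-[(tert-butyldimethylsilyl)oxy]-8-hydroxy-6,6-dimethyloctan-2-one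
Conditions: PPTS (cat.), acetone–H2O (9:1), 55 °C
Reagents that add atoms: water O
Why: Mild acid-catalysed ketal hydrolysis frees the methyl ketone while the hindered secondary TBS ether should survive.

**Step 7**
Reactants: 12 hydroxy ketone
Product: 13 (4R)-4-[(tert-butyldimethylsilyl)oxy]-3,3-dimethyl-7-oxooctanal
Conditions: Dess–Martin periodinane, CH2Cl2, 0 °C → rt
Reagents that add atoms: none
Why: Dess–Martin oxidation takes the primary alcohol to the aldehyde under near-neutral conditions that should not start aldol chemistry of the 1,7-keto aldehyde.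

**Step 8**
Reactants: 13 keto aldehyde
Product: 15 (1S,3R,6S)-3-[(tert-butyldimethylsilyl)oxy]-6-hydroxy-2,2,6-trimethylcyclohexane-1-carbaldehyde, via enamine 14 (not isolated)
Conditions: (S)-proline (20 mol%), CH2Cl2, rt
Reagents that add atoms: none
Why: (S)-Proline condenses with the aldehyde, the more electrophilic and less hindered carbonyl group, to the (E)-enamine 14, whose β-carbon C5a adds to the ketone carbon C9a; hydrolysis of the resulting iminium ion releases 15 and the catalyst. The closest known reaction type is the proline-catalysed intramolecular enolexo aldolisation of 1,7-dicarbonyl compounds to trans-2-hydroxycyclohexanecarbaldehydes. The carbocycle C5a–C6–C7–C8–C9–C9a closes in the 6-enolexo-exo-trig mode. C5a and C9a are both set by the catalyst through a chair transition state in which the carboxylic acid hydrogen-bonds the ketone oxygen: the enamine arm and the developing O–H sit equatorial and the ketone methyl axial, which should give (5aS,9aS) with hydroxyl trans to formyl. The step needs the aldehyde as donor and the ketone as acceptor and not the reverse; faster enamine formation at the aldehyde, the Thorpe–Ingold effect of the C6 gem-dimethyl group and the single enolisable position beside the aldehyde favour this. The C7 silyloxy group is axial in this chair but faces only the axial hydrogens at C5a and C9, whereas an equatorial one would be gauche to both C6 methyl groups, so the resident centre should not override the catalyst.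

**Step 9**
Reactants: 15 aldol
Product: 16 (1S,3R,6S)-3-[(tert-butyldimethylsilyl)oxy]-2,2,6-trimethyl-6-[(triethylsilyl)oxy]cyclohexane-1-carbaldehyde
Conditions: TESOTf, 2,6-lutidine, CH2Cl2, −78 °C
Reagents that add atoms: triethylsilyl trifluoromethanesulfonate CC[Si](CC)(CC)OS(=O)(=O)C(F)(F)F
Why: Triflate silylation of the tertiary β-hydroxy aldehyde at low temperature blocks retro-aldol cleavage and dehydration in the basic steps that follow and provides the oxygen nucleophile for step 15.

**Step 10**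
Reactants: 16 TES ether aldehyde
Product: 17 2-[(1S,3R,6S)-3-[(tert-butyldimethylsilyl)oxy]-2,2,6-trimethyl-6-[(triethylsilyl)oxy]cyclohexyl]ethenyl methyl ether (E/Z mixture)
Conditions: Ph3P(CH2OMe)Cl, KHMDS, THF, 0 °C → rt
Reagents that add atoms: (methoxymethyl)triphenylphosphonium chloride COC[P+](c1ccccc1)(c1ccccc1)c1ccccc1.[Cl-]
Why: Wittig reaction with the methoxymethylene ylide adds C4 as an enol ether; the small ylide should reach the aldehyde despite the two quaternary neighbours of C5a.

**Step 11**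
Reactants: 17 enol ether
Product: 18 2-[(1S,3R,6S)-3-[(tert-butyldimethylsilyl)oxy]-2,2,6-trimethyl-6-[(triethylsilyl)oxy]cyclohexyl]acetaldehyde
Conditions: TFA, CH2Cl2–H2O (20:1), 0 °C
Reagents that add atoms: water O
Why: Acid hydrolysis of the enol ether (protonation at C5, collapse of the hemiacetal) gives the one-carbon-homologated aldehyde; a brief exposure to dilute acid at 0 °C should leave the tertiary TES and the secondary TBS ether intact.

**Step 12**
Reactants: 18 homologated aldehyde
Product: 19 (2Z)-1-[(1S,3R,6S)-3-[(tert-butyldimethylsilyl)oxy]-2,2,6-trimethyl-6-[(triethylsilyl)oxy]cyclohexyl]-3-iodobut-2-ene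
Conditions: EtPPh3I, n-BuLi, THF, rt; I2, −78 °C; NaHMDS, −20 °C; then 18, −78 → −20 °C
Reagents that add atoms: ethyltriphenylphosphonium iodide CC[P+](c1ccccc1)(c1ccccc1)c1ccccc1.[I-]; iodine II
Why: Stork–Zhao-type Wittig olefination with the α-iodo ethylidene ylide should give the trisubstituted (Z)-iodoalkene under kinetic control, which places C5 and the future C2 cis on C3=C4 as the ring requires.

**Step 13**
Reactants: 19 (Z)-vinyl iodide; 20 (tert-butyldimethylsilyloxy)acetaldehyde
Product: 21 (3Z)-1-[(tert-butyldimethylsilyl)oxy]-5-[(1S,3R,6S)-3-[(tert-butyldimethylsilyl)oxy]-2,2,6-trimethyl-6-[(triethylsilyl)oxy]cyclohexyl]-3-methylpent-3-en-2-ol (both C2 epimers)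
Conditions: CrCl2, NiCl2 (cat.), DMSO, rt
Reagents that add atoms: none
Why: Nozaki–Hiyama–Kishi coupling forms the alkenylchromium(III) species with retention of geometry and adds it chemoselectively to the aldehyde, making C2–C3; the carbinol configuration is irrelevant because it is oxidised next.

**Step 14**
Reactants: 21 allylic alcohol
Product: 22 (3Z)-1-[(tert-butyldimethylsilyl)oxy]-5-[(1S,3R,6S)-3-[(tert-butyldimethylsilyl)oxy]-2,2,6-trimethyl-6-[(triethylsilyl)oxy]cyclohexyl]-3-methylpent-3-en-2-one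
Conditions: Dess–Martin periodinane, pyridine, CH2Cl2, 0 °C
Reagents that add atoms: none
Why: Buffered Dess–Martin oxidation of the allylic alcohol should give the (Z)-enone without acid that could isomerise the double bond or cleave the silyl ethers.

**Step 15**
Reactants: 22 (Z)-enone
Product: 23 tert-butyl{[(2R,5aS,7R,9aS)-7-[(tert-butyldimethylsilyl)oxy]-3,6,6,9a-tetramethyl-2,5,5a,6,7,8,9,9a-octahydro-1-benzoxepin-2-yl]methoxy}dimethylsilane
Conditions: Et3SiH (5 equiv), TMSOTf (0.3 equiv), CH2Cl2, −78 → −40 °C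
Reagents that add atoms: none
Why: Proposed new method: TMSOTf activates the enone carbonyl, the C9a silyl ether oxygen adds to C2 (the Z double bond holds C2 within reach of O1), loss of silanolate gives a seven-membered cyclic oxocarbenium ion conjugated with C3=C4, and Et3SiH delivers hydride to C2 on the face opposite the axial C9a methyl group, which should set C2 as R and leave C3=C4 in place as in Ferrier-type reductions; the closest known reaction type is the silane/Lewis acid reductive etherification of hydroxy or silyloxy ketones to tetrahydropyrans and oxepanes, which has not been shown for a tertiary silyl ether closing onto a (Z)-enone.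

**Step 16**
Reactants: 23 bis-silyl oxepene
Product: 24 (2R,5aS,7R,9aS)-2-(hydroxymethyl)-3,6,6,9a-tetramethyl-2,5,5a,6,7,8,9,9a-octahydro-1-benzoxepin-7-ol
Conditions: TBAF, THF, rt → 50 °C
Reagents that add atoms: none
Why: Fluoride cleaves both TBS ethers through Si–F bond formation, and the allylic ether and the alkene are inert to TBAF.

**Step 17**
Reactants: 24 diol
Product: 25 palisadin B, (2R,5aS,7S,9aS)-7-bromo-2-(bromomethyl)-3,6,6,9a-tetramethyl-2,5,5a,6,7,8,9,9a-octahydro-1-benzoxepine
Conditions: CBr4, PPh3, 2,6-lutidine, toluene, 0 → 70 °C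
Reagents that add atoms: tetrabromomethane BrC(Br)(Br)Br
Why: Appel reaction: both alcohols become alkoxyphosphonium ions that bromide displaces in SN2 fashion, the primary one readily and the axial neopentylic C7–O by equatorial attack with inversion to the equatorial (7S) bromide, a conversion known for axial 2,2-dimethylcyclohexanols of this type.

**Compound list**
1 | hex-5-en-2-one | CC(=O)CCC=C | starting material
2 | 2-(but-3-en-1-yl)-2-methyl-1,3-dioxolane | CC1(CCC=C)OCCO1 | intermediate
3 | ozonide, 3-[2-(2-methyl-1,3-dioxolan-2-yl)ethyl]-1,2,4-trioxolane | CC1(CCC2OCOO2)OCCO1 | intermediate (not isolated)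
4 | 3-(2-methyl-1,3-dioxolan-2-yl)propanal | CC1(CCC=O)OCCO1 | intermediate
5 | 3-methylbuta-1,2-diene | CC(C)=C=C | starting material
6 | prenylborane, B-(3-methylbut-2-en-1-yl)diisopinocampheylborane from (+)-α-pinene | CC(C)=CCB([C@@H]1C[C@@H]2C[C@H]([C@H]1C)C2(C)C)[C@@H]1C[C@@H]2C[C@H]([C@H]1C)C2(C)C | intermediate (not isolated)
7 | borinate, O-diisopinocampheylboryl derivative of 8 | CC1(CC[C@@H](OB([C@@H]2C[C@@H]3C[C@H]([C@H]2C)C3(C)C)[C@@H]2C[C@@H]3C[C@H]([C@H]2C)C3(C)C)C(C)(C)C=C)OCCO1 | intermediate (not isolated)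
8 | (3R)-4,4-dimethyl-1-(2-methyl-1,3-dioxolan-2-yl)hex-5-en-3-ol | CC1(CC[C@@H](O)C(C)(C)C=C)OCCO1 | intermediate
9 | tert-butyl{[(3R)-4,4-dimethyl-1-(2-methyl-1,3-dioxolan-2-yl)hex-5-en-3-yl]oxy}dimethylsilane | CC1(CC[C@@H](O[Si](C)(C)C(C)(C)C)C(C)(C)C=C)OCCO1 | intermediate
10 | alkylborane, B-alkyl-9-borabicyclo[3.3.1]nonane from 9 (boron on the terminal carbon) | CC1(CC[C@@H](O[Si](C)(C)C(C)(C)C)C(C)(C)CCB2C3CCCC2CCC3)OCCO1 | intermediate (not isolated)
11 | (4R)-4-[(tert-butyldimethylsilyl)oxy]-3,3-dimethyl-6-(2-methyl-1,3-dioxolan-2-yl)hexan-1-ol | CC1(CC[C@@H](O[Si](C)(C)C(C)(C)C)C(C)(C)CCO)OCCO1 | intermediate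
12 | (5R)-5-[(tert-butyldimethylsilyl)oxy]-8-hydroxy-6,6-dimethyloctan-2-one | CC(=O)CC[C@@H](O[Si](C)(C)C(C)(C)C)C(C)(C)CCO | intermediate
13 | (4R)-4-[(tert-butyldimethylsilyl)oxy]-3,3-dimethyl-7-oxooctanal | O=CCC(C)(C)[C@H](O[Si](C)(C)C(C)(C)C)CCC(C)=O | intermediate (key-step precursor)
14 | enamine, (E)-enamine of the aldehyde of 13 with (S)-proline | OC(=O)[C@@H]1CCCN1/C=C/C(C)(C)[C@H](O[Si](C)(C)C(C)(C)C)CCC(C)=O | intermediate (not isolated)
15 | (1S,3R,6S)-3-[(tert-butyldimethylsilyl)oxy]-6-hydroxy-2,2,6-trimethylcyclohexane-1-carbaldehyde | O=C[C@H]1C(C)(C)[C@H](O[Si](C)(C)C(C)(C)C)CC[C@]1(C)O | intermediate (key-step product)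
16 | (1S,3R,6S)-3-[(tert-butyldimethylsilyl)oxy]-2,2,6-trimethyl-6-[(triethylsilyl)oxy]cyclohexane-1-carbaldehyde | O=C[C@H]1C(C)(C)[C@H](O[Si](C)(C)C(C)(C)C)CC[C@]1(C)O[Si](CC)(CC)CC | intermediate
17 | 2-[(1S,3R,6S)-3-[(tert-butyldimethylsilyl)oxy]-2,2,6-trimethyl-6-[(triethylsilyl)oxy]cyclohexyl]ethenyl methyl ether (E/Z mixture) | COC=C[C@H]1C(C)(C)[C@H](O[Si](C)(C)C(C)(C)C)CC[C@]1(C)O[Si](CC)(CC)CC | intermediate
18 | 2-[(1S,3R,6S)-3-[(tert-butyldimethylsilyl)oxy]-2,2,6-trimethyl-6-[(triethylsilyl)oxy]cyclohexyl]acetaldehyde | O=CC[C@H]1C(C)(C)[C@H](O[Si](C)(C)C(C)(C)C)CC[C@]1(C)O[Si](CC)(CC)CC | intermediate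
19 | (2Z)-1-[(1S,3R,6S)-3-[(tert-butyldimethylsilyl)oxy]-2,2,6-trimethyl-6-[(triethylsilyl)oxy]cyclohexyl]-3-iodobut-2-ene | C/C(I)=C/C[C@H]1C(C)(C)[C@H](O[Si](C)(C)C(C)(C)C)CC[C@]1(C)O[Si](CC)(CC)CC | intermediate
20 | (tert-butyldimethylsilyloxy)acetaldehyde | O=CCO[Si](C)(C)C(C)(C)C | starting material
21 | (3Z)-1-[(tert-butyldimethylsilyl)oxy]-5-[(1S,3R,6S)-3-[(tert-butyldimethylsilyl)oxy]-2,2,6-trimethyl-6-[(triethylsilyl)oxy]cyclohexyl]-3-methylpent-3-en-2-ol (C2 epimers) | C/C(C(O)CO[Si](C)(C)C(C)(C)C)=C/C[C@H]1C(C)(C)[C@H](O[Si](C)(C)C(C)(C)C)CC[C@]1(C)O[Si](CC)(CC)CC | intermediate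
22 | (3Z)-1-[(tert-butyldimethylsilyl)oxy]-5-[(1S,3R,6S)-3-[(tert-butyldimethylsilyl)oxy]-2,2,6-trimethyl-6-[(triethylsilyl)oxy]cyclohexyl]-3-methylpent-3-en-2-one | C/C(C(=O)CO[Si](C)(C)C(C)(C)C)=C/C[C@H]1C(C)(C)[C@H](O[Si](C)(C)C(C)(C)C)CC[C@]1(C)O[Si](CC)(CC)CC | intermediate
23 | tert-butyl{[(2R,5aS,7R,9aS)-7-[(tert-butyldimethylsilyl)oxy]-3,6,6,9a-tetramethyl-2,5,5a,6,7,8,9,9a-octahydro-1-benzoxepin-2-yl]methoxy}dimethylsilane | CC1=CC[C@H]2C(C)(C)[C@H](O[Si](C)(C)C(C)(C)C)CC[C@]2(C)O[C@H]1CO[Si](C)(C)C(C)(C)C | intermediate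
24 | (2R,5aS,7R,9aS)-2-(hydroxymethyl)-3,6,6,9a-tetramethyl-2,5,5a,6,7,8,9,9a-octahydro-1-benzoxepin-7-ol | CC1=CC[C@H]2C(C)(C)[C@H](O)CC[C@]2(C)O[C@H]1CO | intermediate
25 | palisadin B, (2R,5aS,7S,9aS)-7-bromo-2-(bromomethyl)-3,6,6,9a-tetramethyl-2,5,5a,6,7,8,9,9a-octahydro-1-benzoxepine | CC1=CC[C@H]2C(C)(C)[C@@H](Br)CC[C@]2(C)O[C@H]1CBr | target

**Step count**
Total: 17 steps. Longest linear sequence: 17 steps (1 → 25).

**Steps most likely to fail**

1. Step 15 (proposed new method). The silyl ether oxygen may add to C4 of the activated enone and close a five-membered ring by conjugate addition instead of attacking C2. The silane may also reduce the activated ketone before ring closure, or the tertiary C9a–O bond may ionise under the Lewis acid. The fallback uses known reactions only, sets out from aldehyde 18 and comes back at diol 24. Wittig methylenation (Ph3P=CH2, THF) would give the terminal alkene F1. HF·pyridine in THF/pyridine would remove the tertiary triethylsilyl group and give the tertiary alcohol F2. Its lithium alkoxide (n-BuLi, THF, −78 °C) and methacryloyl chloride would give the methacrylate F3. Ring-closing metathesis (second-generation Grubbs catalyst, toluene, 80 °C) would then close the seven-membered unsaturated lactone F4 at C3=C4, so that O1 is already bonded to C2 before the ring alkene exists. Tebbe methylenation would give the exocyclic enol ether F5. Hydroboration with 9-BBN on the face away from the C9a methyl group, followed by NaOH/H2O2, would give the primary alcohol F6 with C2 as R. TBAF then gives 24.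

2. Step 8 (key step). The enamine carbon C5a is neopentylic and may add too slowly to the methyl ketone. Enamine formation at the ketone with closure onto the aldehyde, or dehydration of the aldol to the conjugated cyclohexenecarbaldehyde, could then take over. Facial selectivity may also erode because the wanted chair carries both the C7 silyloxy group and the C9a methyl group axial. The fallback takes the resident stereocentre out of the aldol and sets it afterwards; it sets out from alcohol 8 and comes back at enol ether 17. Hydroboration–oxidation of 8 (9-BBN; NaOH, H2O2) would give the diol F7. Excess Dess–Martin periodinane would give the keto aldehyde ketal F8, and PPTS in wet acetone the achiral dioxo aldehyde F9. The same (S)-proline closure on F9, where only the catalyst decides C5a and C9a, would give the keto aldol F10, and TESOTf/2,6-lutidine its silyl ether F11. Wittig methoxymethylenation, which should take the aldehyde and not the ketone flanked by the quaternary carbon, would give the enol ether ketone F12. L-Selectride (THF, −78 °C) attacks from the equatorial side and would give the axial (7R) alcohol F13. TBSOTf/2,6-lutidine then gives 17.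

3. Step 17. At the neopentylic C7 the axial oxyphosphonium group may leave by E2 toward C8, or with a 1,2-shift of the antiperiplanar axial C6 methyl group, instead of being displaced. The fallback separates the two brominations and uses a non-ionising sulfonate; it sets out from diol 24 and comes back at target 25. A selective Appel reaction at the primary alcohol (CBr4, PPh3, CH2Cl2, 0 °C) would give the bromo alcohol F14. NaH and 1,1′-sulfonyldiimidazole (DMF, −30 °C) would give the imidazole-1-sulfonate F15. Bu4NBr in toluene at 80 °C should then displace it with inversion to give 25.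

**Further compounds**
F1 | step 15 | 3-[(1S,3R,6S)-3-[(tert-butyldimethylsilyl)oxy]-2,2,6-trimethyl-6-[(triethylsilyl)oxy]cyclohexyl]prop-1-ene | C=CC[C@H]1C(C)(C)[C@H](O[Si](C)(C)C(C)(C)C)CC[C@]1(C)O[Si](CC)(CC)CC
F2 | step 15 | (1S,2S,4R)-4-[(tert-butyldimethylsilyl)oxy]-1,3,3-trimethyl-2-(prop-2-en-1-yl)cyclohexan-1-ol | C=CC[C@H]1C(C)(C)[C@H](O[Si](C)(C)C(C)(C)C)CC[C@]1(C)O
F3 | step 15 | (1S,2S,4R)-4-[(tert-butyldimethylsilyl)oxy]-1,3,3-trimethyl-2-(prop-2-en-1-yl)cyclohexyl 2-methylprop-2-enoate | C=CC[C@H]1C(C)(C)[C@H](O[Si](C)(C)C(C)(C)C)CC[C@]1(C)OC(=O)C(C)=C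
F4 | step 15 | (5aS,7R,9aS)-7-[(tert-butyldimethylsilyl)oxy]-3,6,6,9a-tetramethyl-5a,6,7,8,9,9a-hexahydro-1-benzoxepin-2(5H)-one | CC1=CC[C@H]2C(C)(C)[C@H](O[Si](C)(C)C(C)(C)C)CC[C@]2(C)OC1=O
F5 | step 15 | tert-butyldimethyl{[(5aS,7R,9aS)-3,6,6,9a-tetramethyl-2-methylidene-2,5,5a,6,7,8,9,9a-octahydro-1-benzoxepin-7-yl]oxy}silane | CC1=CC[C@H]2C(C)(C)[C@H](O[Si](C)(C)C(C)(C)C)CC[C@]2(C)OC1=C
F6 | step 15 | [(2R,5aS,7R,9aS)-7-[(tert-butyldimethylsilyl)oxy]-3,6,6,9a-tetramethyl-2,5,5a,6,7,8,9,9a-octahydro-1-benzoxepin-2-yl]methanol | CC1=CC[C@H]2C(C)(C)[C@H](O[Si](C)(C)C(C)(C)C)CC[C@]2(C)O[C@H]1CO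
F7 | step 8 | (4R)-3,3-dimethyl-6-(2-methyl-1,3-dioxolan-2-yl)hexane-1,4-diol | CC1(CC[C@@H](O)C(C)(C)CCO)OCCO1
F8 | step 8 | 3,3-dimethyl-6-(2-methyl-1,3-dioxolan-2-yl)-4-oxohexanal | CC1(CCC(=O)C(C)(C)CC=O)OCCO1
F9 | step 8 | 3,3-dimethyl-4,7-dioxooctanal | CC(=O)CCC(=O)C(C)(C)CC=O
F10 | step 8 | (1S,6S)-6-hydroxy-2,2,6-trimethyl-3-oxocyclohexane-1-carbaldehyde | O=C[C@H]1C(C)(C)C(=O)CC[C@]1(C)O
F11 | step 8 | (1S,6S)-2,2,6-trimethyl-3-oxo-6-[(triethylsilyl)oxy]cyclohexane-1-carbaldehyde | O=C[C@H]1C(C)(C)C(=O)CC[C@]1(C)O[Si](CC)(CC)CC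
F12 | step 8 | (3S,4S)-3-(2-methoxyethenyl)-2,2,4-trimethyl-4-[(triethylsilyl)oxy]cyclohexan-1-one (E/Z mixture) | COC=C[C@H]1C(C)(C)C(=O)CC[C@]1(C)O[Si](CC)(CC)CC
F13 | step 8 | (1R,3S,4S)-3-(2-methoxyethenyl)-2,2,4-trimethyl-4-[(triethylsilyl)oxy]cyclohexan-1-ol (E/Z mixture) | COC=C[C@H]1C(C)(C)[C@H](O)CC[C@]1(C)O[Si](CC)(CC)CC
F14 | step 17 | (2R,5aS,7R,9aS)-2-(bromomethyl)-3,6,6,9a-tetramethyl-2,5,5a,6,7,8,9,9a-octahydro-1-benzoxepin-7-ol | CC1=CC[C@H]2C(C)(C)[C@H](O)CC[C@]2(C)O[C@H]1CBr
F15 | step 17 | (2R,5aS,7R,9aS)-2-(bromomethyl)-3,6,6,9a-tetramethyl-2,5,5a,6,7,8,9,9a-octahydro-1-benzoxepin-7-yl 1H-imidazole-1-sulfonate | CC1=CC[C@H]2C(C)(C)[C@H](OS(=O)(=O)n3ccnc3)CC[C@]2(C)O[C@H]1CBr
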